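**Retrosynthetic overview**
- Feature: in flavanone numbering, C4a of ring A is bonded to three oxidised carbons (the C4 ketone, C5 bearing OMe and C8a bearing O1). It therefore maps onto the doubly nucleophilic methyl carbon of benzalacetone, which also supplies C4, C3, C2 and the phenyl ring.
- Last disconnection, O1–C2: an enantioselective oxa-Michael closure of the dihydropyranone ring from the ring-A-dearomatised chalcone sets (S)-C2.
- Key disconnection, C4a–C8a and C4a–C5: a [5+1] annulation joins the benzalacetone methyl carbon to a C8a–C8–C7–C6–C5 bis-electrophile (acid chloride at C8a, β,β-dimethoxy enone ending at C5). Ring A forms with C8 already quaternary and the 5-OMe in place.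
- The bis-electrophile comes from diprenylmalonyl dichloride and 1,1-dimethoxyethene; the dichloride comes from dimethyl malonate and prenyl bromide.
- Ring order: carbocyclic ring A first, then the O-heterocycle; the phenyl ring is bought.

Key step: step 5

Remark (assumption): the sense of induction of the cinchona thiourea in step 6 cannot be fixed on paper for this substrate class; the quinine- or quinidine-derived pseudoenantiomer that delivers (S)-C2 is to be chosen in a first small-scale run.

**Step 1**
Reactants: 1 dimethyl malonate; 2 prenyl bromide (1-bromo-3-methylbut-2-ene)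
Product: 4 dimethyl 2,2-bis(3-methylbut-2-en-1-yl)malonate, via monoprenyl malonate 3 (not isolated)
Conditions: NaH (2.3 equiv), 2 (2.3 equiv), THF/DMF, 0 °C → rt
Reagents that add atoms: none
Why: Malonic ester dialkylation, in which each deprotonation gives a stabilised enolate that is C-alkylated by the primary allylic bromide in an SN2 reaction, the second alkylation following in the same pot; no stereocentre is formed.

**Step 2**
Reactants: 4 dimethyl 2,2-bis(3-methylbut-2-en-1-yl)malonate
Product: 6 2,2-bis(3-methylbut-2-en-1-yl)malonic acid, via dipotassium diprenylmalonate 5 (not isolated)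
Conditions: KOH (5 equiv), EtOH/H2O, reflux; then cold 2 M HCl to pH 1, Et2O extraction
Reagents that add atoms: potassium hydroxide, [K+].[OH-]
Why: Saponification of both esters under reflux is standard for 2,2-dialkylmalonates, the free 2,2-disubstituted malonic acid should not decarboxylate at room temperature, and the prenyl alkenes should tolerate brief contact with cold dilute aqueous acid.

**Step 3**
Reactants: 6 2,2-bis(3-methylbut-2-en-1-yl)malonic acid
Product: 7 2,2-bis(3-methylbut-2-en-1-yl)malonyl dichloride
Conditions: 1-chloro-N,N,2-trimethylprop-1-en-1-amine (2.2 equiv), CH2Cl2, 0 °C → rt; amide by-product removed in vacuo, bulb-to-bulb distillation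
Reagents that add atoms: 1-chloro-N,N,2-trimethylprop-1-en-1-amine, CC(C)=C(Cl)N(C)C
Why: Acid chloride formation with an α-chloroenamine proceeds through an acyloxyiminium chloride and ends in a neutral amide, so no HCl is liberated that could add across the trisubstituted prenyl alkenes.

**Step 4**
Reactants: 7 2,2-bis(3-methylbut-2-en-1-yl)malonyl dichloride; 8 1,1-dimethoxyethene
Product: 9 5,5-dimethoxy-3-oxo-2,2-bis(3-methylbut-2-en-1-yl)pent-4-enoyl chloride
Conditions: 8 (1.0 equiv) added slowly to 7 (1.1 equiv), Et3N (1.1 equiv), Et2O, −30 → 0 °C; filtration under argon; used at once as a cold solution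
Reagents that add atoms: none
Why: C-Acylation of a ketene acetal by an acid chloride with loss of HCl to triethylamine is a known route to β,β-dimethoxy enones; 7 has no α-hydrogen and cannot form a ketene, and slow addition to a slight excess of 7 at low temperature should favour reaction at one COCl only, because the remaining one is then more hindered and flanked by a weaker acceptor.

**Step 5**
Reactants: 9 5,5-dimethoxy-3-oxo-2,2-bis(3-methylbut-2-en-1-yl)pent-4-enoyl chloride; 10 (E)-4-phenylbut-3-en-2-one (benzalacetone)
Product: 13 (E)-4-cinnamoyl-5-hydroxy-3-methoxy-6,6-bis(3-methylbut-2-en-1-yl)cyclohexa-2,4-dien-1-one, via lithium enolate 11 (not isolated), via acyclic 3,5,7-trione 12 (not isolated)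
Conditions: 10 (2.1 equiv), LiHMDS (2.1 equiv), THF, −78 °C; then 9 (1.0 equiv) in THF, −78 °C → rt; cold 0.5 M HCl work-up
Reagents that add atoms: lithium bis(trimethylsilyl)amide, [Li+].C[Si](C)(C)[N-][Si](C)(C)C (supplies only the lithium of 11; no atom of it remains in 13)
Why: Proposed new method: enolate 11 (10 has acidic hydrogens only on its methyl group) attacks the acid chloride of 9 to form C4a–C8a, the second equivalent of 11 converts the resulting trione 12 into its lithium diketonate, and on warming the diketonate carbon C4a adds to C5 of the β,β-dimethoxy enone and methoxide is expelled (C4a–C5), after which the methoxide deprotonates the strongly acidic product and so pulls the sequence forward. The closest known reactions are the C-acylation of ketone lithium enolates by acid chlorides with two equivalents of enolate and the replacement of an alkoxy group of α-oxo ketene acetals by 1,3-dicarbonyl carbanions; their one-pot union as a [5+1] annulation has not been described, the nearest annulation being the double-Michael [5+1] reaction of divinyl ketones with active methylene compounds. Ring A closes by a 6-endo-trig conjugate addition–elimination at C5, helped by the gem-dialkyl effect of quaternary C8. No stereocentre is created. The step requires attack at COCl before any attack at C5, C7 or the cinnamoyl alkene, C- instead of O-acylation, and C- instead of O-cyclisation: the first should follow from the much higher electrophilicity of the acid chloride at −78 °C, the second from the lithium counter-ion in THF with excess enolate, and the third from the reversibility of O-attack at the ketene acetal against the irreversible formation of the product anion. Since 9 has no α-hydrogen and delivers C8 already quaternary and C5 already as its methyl ether, ring A cannot aromatise and no later regioselective O-methylation is called for.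

**Step 6**
Reactants: 13 (E)-4-cinnamoyl-5-hydroxy-3-methoxy-6,6-bis(3-methylbut-2-en-1-yl)cyclohexa-2,4-dien-1-one
Product: 14 Griffinone A [(2S)-5-methoxy-8,8-bis(3-methylbut-2-en-1-yl)-2-phenyl-2,3-dihydro-4H-chromene-4,7(8H)-dione]
Conditions: 1-[3,5-bis(trifluoromethyl)phenyl]-3-(9-deoxy-9-epi-cinchona-alkaloid-9-yl)thiourea (quinine or quinidine series, 10 mol %), toluene, −20 °C
Reagents that add atoms: none
Why: Proposed new method: the quinuclidine nitrogen should deprotonate the acidic C8a enol (a vinylogous acid) to a chiral ammonium enolate while the thiourea hydrogen-bonds the cinnamoyl carbonyl, so that the enolate oxygen adds in a 6-endo-trig oxa-Michael reaction to the Si face of the β-carbon, which gives (S)-C2, and the ammonium ion protonates C3; the closest known reaction is the bifunctional amine–thiourea-catalysed cyclisation of 2'-hydroxychalcones (and their α-carboxylate-activated analogues) to flavanones, not yet shown for β-triketone enols, and the reaction is run cold and stopped early so that retro-oxa-Michael equilibration does not erode the ee.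

**Compound list**
1 | dimethyl malonate | COC(=O)CC(=O)OC | starting material
2 | prenyl bromide (1-bromo-3-methylbut-2-ene) | CC(C)=CCBr | starting material
3 | dimethyl 2-(3-methylbut-2-en-1-yl)malonate | COC(=O)C(CC=C(C)C)C(=O)OC | intermediate
4 | dimethyl 2,2-bis(3-methylbut-2-en-1-yl)malonate | COC(=O)C(CC=C(C)C)(CC=C(C)C)C(=O)OC | intermediate
5 | dipotassium 2,2-bis(3-methylbut-2-en-1-yl)malonate | [K+].[K+].[O-]C(=O)C(CC=C(C)C)(CC=C(C)C)C([O-])=O | intermediate
6 | 2,2-bis(3-methylbut-2-en-1-yl)malonic acid | OC(=O)C(CC=C(C)C)(CC=C(C)C)C(=O)O | intermediate
7 | 2,2-bis(3-methylbut-2-en-1-yl)malonyl dichloride | ClC(=O)C(CC=C(C)C)(CC=C(C)C)C(=O)Cl | intermediate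
8 | 1,1-dimethoxyethene | C=C(OC)OC | starting material
9 | 5,5-dimethoxy-3-oxo-2,2-bis(3-methylbut-2-en-1-yl)pent-4-enoyl chloride | COC(OC)=CC(=O)C(CC=C(C)C)(CC=C(C)C)C(=O)Cl | intermediate
10 | (E)-4-phenylbut-3-en-2-one (benzalacetone) | CC(=O)/C=C/c1ccccc1 | starting material
11 | lithium (E)-4-phenylbuta-1,3-dien-2-olate | C=C(O[Li])/C=C/c1ccccc1 | intermediate
12 | (E)-1,1-dimethoxy-4,4-bis(3-methylbut-2-en-1-yl)-9-phenylnona-1,8-diene-3,5,7-trione (present as its lithium diketonate) | COC(OC)=CC(=O)C(CC=C(C)C)(CC=C(C)C)C(=O)CC(=O)/C=C/c1ccccc1 | intermediate
13 | (E)-4-cinnamoyl-5-hydroxy-3-methoxy-6,6-bis(3-methylbut-2-en-1-yl)cyclohexa-2,4-dien-1-one | COC1=CC(=O)C(CC=C(C)C)(CC=C(C)C)C(O)=C1C(=O)/C=C/c1ccccc1 | intermediate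
14 | Griffinone A, (2S)-5-methoxy-8,8-bis(3-methylbut-2-en-1-yl)-2-phenyl-2,3-dihydro-4H-chromene-4,7(8H)-dione | COC1=CC(=O)C(CC=C(C)C)(CC=C(C)C)C2=C1C(=O)C[C@@H](c1ccccc1)O2 | target

**Step count**
Total steps: 6. Longest linear sequence: 6 (steps 1 to 6; 8 and 10 are commercial).

**Steps most likely to fail**

Step 5 (proposed new method). Possible failures are O-acylation of the enolate, slow or O-selective ring closure of the chelated lithium diketonate, self-destruction of 9 by attack of a methoxy oxygen on its own acid chloride before the enolate arrives, and conjugate addition of enolate or methoxide to the cinnamoyl alkene. The fallback uses known chemistry and sets out from prenyl bromide 2 and commercially available cardamonin F1 [(E)-2',4'-dihydroxy-6'-methoxychalcone]. With NaOMe (2.2 equiv) in MeOH at 0 °C → rt and 2 (2.2 equiv), the phenolate is C-prenylated at C3', the carbon between the two oxygenated carbons, to give 3'-prenylcardamonin F2. A second alkylation at the same carbon dearomatises the ring (the known dearomative gem-C-alkylation of acylphloroglucinols) and gives 13. Regioisomeric C5'- and O-prenylated products would be removed by chromatography. The fallback rejoins the route at 13.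

Step 6 (proposed new method). Possible failures are poor facial selectivity in a loosely organised ion pair, loss of ee through reversible ring opening (E1cB retro-oxa-Michael, the trione enolate being a good leaving group), and incomplete conversion. The fallback uses known chemistry and sets out from 13. Cyclisation without stereocontrol (NaOAc, EtOH, 60 °C) should give racemic Griffinone A F3. Its enantiomers are separated by preparative HPLC on a polysaccharide chiral stationary phase to give 14. The unwanted (R)-enantiomer is re-equilibrated to F3 with the same base and recycled. The fallback rejoins the route at 14.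

Step 4. Possible failures are acylation at both acid chloride groups, intramolecular O-acylation with loss of chloromethane to a 6-methoxypyran-2,4-dione, and hydrolysis on handling, since 9 cannot be purified. The fallback sets out from 7 and moves the differentiation of the two carboxyl groups to a stage that can be chromatographed.
- 7 is treated with 2-(trimethylsilyl)ethanol (1.0 equiv) and pyridine in CH2Cl2 at −20 °C to give 2-(trimethylsilyl)ethyl 2-(chlorocarbonyl)-5-methyl-2-(3-methylbut-2-en-1-yl)hex-4-enoate F4.
- The crude mixture is treated with excess 8 and Et3N to give 2-(trimethylsilyl)ethyl 5,5-dimethoxy-3-oxo-2,2-bis(3-methylbut-2-en-1-yl)pent-4-enoate F5. This neutral ester is freed from the diester and bis(ketene acetal) by-products on Et3N-deactivated silica.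
- Anhydrous TBAF (1.0 equiv, THF, 0 °C) cleaves the silylethyl ester to tetrabutylammonium 5,5-dimethoxy-3-oxo-2,2-bis(3-methylbut-2-en-1-yl)pent-4-enoate F6.
- F6 is converted without isolation by oxalyl chloride (1.0 equiv, −40 °C), with no HCl formed, into 9, which is used at once. The fallback rejoins the route at 9.

**Further compounds**
F1 | step 5 | cardamonin, (E)-1-(2,4-dihydroxy-6-methoxyphenyl)-3-phenylprop-2-en-1-one (commercial) | COc1cc(O)cc(O)c1C(=O)/C=C/c1ccccc1
F2 | step 5 | 3'-prenylcardamonin, (E)-1-[2,4-dihydroxy-6-methoxy-3-(3-methylbut-2-en-1-yl)phenyl]-3-phenylprop-2-en-1-one | COc1cc(O)c(CC=C(C)C)c(O)c1C(=O)/C=C/c1ccccc1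
F3 | step 6 | racemic Griffinone A | COC1=CC(=O)C(CC=C(C)C)(CC=C(C)C)C2=C1C(=O)CC(c1ccccc1)O2
F4 | step 4 | 2-(trimethylsilyl)ethyl 2-(chlorocarbonyl)-5-methyl-2-(3-methylbut-2-en-1-yl)hex-4-enoate | C[Si](C)(C)CCOC(=O)C(CC=C(C)C)(CC=C(C)C)C(=O)Cl
F5 | step 4 | 2-(trimethylsilyl)ethyl 5,5-dimethoxy-3-oxo-2,2-bis(3-methylbut-2-en-1-yl)pent-4-enoate | COC(OC)=CC(=O)C(CC=C(C)C)(CC=C(C)C)C(=O)OCC[Si](C)(C)C
F6 | step 4 | tetrabutylammonium 5,5-dimethoxy-3-oxo-2,2-bis(3-methylbut-2-en-1-yl)pent-4-enoate | CCCC[N+](CCCC)(CCCC)CCCC.COC(OC)=CC(=O)C(CC=C(C)C)(CC=C(C)C)C([O-])=O
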